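The rate constants of this flask are not given, but you can do without them if you divide one rate by another so that time drops out.

- south-east: substrate 0.39 M (in portions, 3); first nucleophile 2 equiv; second nucleophile 1 equiv; run made earlier; portions every 40 s
- flask: substrate 0.39 M (in portions, 3); first nucleophile 2.00 equiv; second nucleophile 0.700 equiv; time 2.5 h; the portions of substrate follow each other after 40 s, the first at the start

south-east run (percent of the substrate charged)

| time / min | target / % | other capture product / % |
|---|---|---|
| 4.00 | 0.9 | 44.4 |
| 12.0 | 2.6 | 77.3 |
| 20.0 | 4.8 | 84.1 |
| 30.0 | 4.3 | 83.5 |
| 50.0 | 4.8 | 84.3 |

(readings scatter by 0.5 percentage points)

- steps thought possible: intermediate -> solvolysis product; substrate -> intermediate; first nucleophile + intermediate -> target; second nucleophile + intermediate -> other capture product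
- the reaction counts as stopped when no species that holds the substrate changes by six tenths of a point or more over the second half of the time

1. why nothing more happens at 2.5 h, or that something still does (all of the substrate has reacted / the first nucleophile has run out first / it is still moving / the second nucleophile has run out first)
2. how much target there is at 2.5 h, in percent of the substrate charged
3. how much other capture product there is at 2.5 h, in percent of the substrate charged
4. how much solvolysis product there is at 2.5 h, in percent of the substrate charged

The two recipes differ in the second nucleophile. In the south-east run the other capture product stands flat from 20.0 min, at a mean of 84.0 %. The asked 2.5 h is far longer than that, so I expect the substrate to have reacted.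

Let n be the second nucleophile left, as a fraction of the substrate charge, and s its starting value. Each intermediate is either captured by the second nucleophile, at a rate proportional to n, or leaks to target or solvolysis product. Dividing the rates gives a capture share n/(n+h), with no time in it. Here h is the half-capture level, the n at which capture equals leak, an inverse selectivity factor. Summed over the substrate, this gives h·ln(s/n) + s − n = 1. The south-east plateau, as read, gives h = 0.0876, and I carry it over because the substrate and first nucleophile charges match.

Two extremes can be done in the head. With no leak, the flask's capture equals its charge, s = 0.700, or 70.0 %. If the flask used the same fraction of its second nucleophile as the south-east run, capture would be 58.8 %. With less second nucleophile per substrate than the south-east run, the flask must use a larger fraction, so I put its capture between these. Solving gives n = 0.0184, so capture is 68.2 %. Splitting the remainder by the plateau share of target in the leak, 0.289, gives target 9.20 % and solvolysis product 22.6 %.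

The forecast, close to mine but not identical, said all of the substrate has reacted, with target 9.3 %, other capture product 68.2 % and solvolysis product 22.5 %: “The second nucleophile is nearly but not fully consumed”.

The flask gives all of the substrate has reacted, with target 8.62 %, other capture product 68.3 % and solvolysis product 23.1 %.

    intermediate → solvolysis product (k = 0.325 /s)
    substrate → intermediate (k = 0.00340 /s)
    first nucleophile + intermediate → target (k = 0.159 /M/s)
    second nucleophile + intermediate → other capture product (k = 13.4 /M/s)

For each intermediate in this flask, the leak, with the first nucleophile as it stands at 2.50 h, runs at 0.444 /s, while capture runs at 3.66 /s at the start, faster than the leak, and at 0.0893 /s at 2.50 h, slower than the leak. By then n is 0.0171, less than h.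

In the neighbour flask with 0.170 equiv of second nucleophile, the same h leaves 0.00767 % of that second nucleophile's charge, so capture is about 17.0 % and the leak about 83.0 %. Computed, that flask holds 17.0 % other capture product, 22.0 % target and 61.0 % solvolysis product, with 0.0055 % of the second nucleophile left.

(The earlier runs and the new flask stem from a simulated flask for substances that don't exist; scatter was added.)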